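(The numbers in the tables stem from a simulated flask with made-up constants; the scatter is artificial.)

The leftover comes first: each starting material taken into intermediate A costs one coupling partner, so in Monday's, Wednesday's and Friday's flasks, which share a charge, the balance of the charges, once the starting material is taken up, leaves 0.100 mM of coupling partner, 33.3% of its own charge, and starting material is the limiting reagent.

| setting | red | Friday's | Wednesday's | Monday's |
|---|---|---|---|---|
| starting material | 4.0 × 10⁻⁴ M | 2.0 × 10⁻⁴ M | 2.0 × 10⁻⁴ M | 2.0 × 10⁻⁴ M |
| coupling partner | 0.30 mM | 0.300 mM | 0.300 mM | 0.300 mM |
| remark | run made earlier |  |  |  |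
| time |  | 10 min | 15 min | 20 min |

red run (percent of the starting material charged)

| time / s | starting material / % | intermediate C / % | intermediate B / % | product / % | intermediate D / % | intermediate A / % |
|---|---|---|---|---|---|---|
| 10.0 | 64.8 | 1.7 | 6.6 | 13.9 | 0.5 | 14.0 |
| 15.0 | 58.5 | 1.9 | 9.8 | 11.9 | 0.4 | 17.5 |
| 20.0 | 53.7 | 3.1 | 11.4 | 10.1 | 1.1 | 20.3 |
| 30.0 | 45.3 | 6.3 | 15.2 | 6.9 | 1.8 | 23.9 |
| 50.0 | 33.9 | 12.9 | 20.6 | 4.1 | 4.0 | 24.8 |
| 80.0 | 23.1 | 21.0 | 23.8 | 2.7 | 6.8 | 22.0 |
| 120 | 16.7 | 30.1 | 25.5 | 1.1 | 9.4 | 17.2 |

(standard deviation of a reading: 0.3 percentage points)

- for product the idle adduct is counted in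
- the numbers in the tables scatter by 0.3 percentage points (one standard deviation)
- steps thought possible: starting material + coupling partner <-> product; starting material + coupling partner -> intermediate A; starting material <-> intermediate B; intermediate A <-> intermediate C; intermediate C <-> intermediate D; coupling partner + product <-> idle adduct

- which of these there is most of at the end, counted by the starting material in it, Friday's (intermediate D / intermediate B / intermediate C / intermediate A)
- which of these there is most of at the end, counted by the starting material in it, Wednesday's (intermediate D / intermediate B / intermediate C / intermediate A)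
- which of these there is most of at the end, counted by the starting material in it, Monday's (intermediate D / intermediate B / intermediate C / intermediate A)
- final amount of the leader among these, as a percentage of the starting material charged, in Friday's
- final amount of the leader among these, as a percentage of the starting material charged, in Wednesday's
- final amount of the leader among these, as a percentage of the starting material charged, in Monday's

I draw c(intermediate C) for Monday's flask. The steps feed intermediate C through intermediate A, so its curve starts flat: at 10.0 s the red run reads 1.7% against 14.0%. The pool of intermediates A, C and D rises in the red run around 15.0 s; divided by the starting material and free coupling partner there and scaled to Monday's charge, that slope gives 0.0246 s⁻¹, which I read as a half-life of 28.2 s for free starting material by this capture.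

For the knee, c(intermediate C)+c(intermediate D) in the red run gains 0.00423 s⁻¹ of the charge between 20.0 s and 50.0 s, and 0.00292 s⁻¹ between 80.0 s and 120 s. Set against the mean readings of intermediates A and C, these give 0.0202 s⁻¹ forward and 0.00406 s⁻¹ back, so the pair relaxes with a half-life of 28.6 s. The crossing lies between 80.0 s and 120 s, where the red run's intermediate C passes intermediate A.

At 120 s in the red run, intermediate D reads 0.312 of intermediate C. So I carry the C share, c(intermediate C) over c(intermediate A)+c(intermediate C)+c(intermediate D) at rest: 66.1%. The level is this share times the ceiling, the fraction of the starting material that the coupling partner can take up, which is one here, since cA is smaller than cB. Intermediate B outweighs starting material at 120 s in the red run, so that store arrives late, and I expect Friday's furthest below the level.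

The forecast gives intermediate C at 63.2% for Friday's, intermediate C at 65% for Wednesday's and intermediate C at 65.6% for Monday's: “C is therefore about 66% of the pool and leads in all three runs.”

The flasks give intermediate C at 61.7% for Friday's, intermediate C at 64.8% for Wednesday's and intermediate C at 66.1% for Monday's.

    starting material + coupling partner ⇌ product (K = 910 L mol⁻¹, k = 450 L mol⁻¹ s⁻¹)
    starting material + coupling partner → intermediate A (k = 100 L mol⁻¹ s⁻¹)
    starting material ⇌ intermediate B (K = 1.60, k = 0.00930 s⁻¹)
    intermediate A ⇌ intermediate C (K = 6.40, k = 0.0180 s⁻¹)
    intermediate C ⇌ intermediate D (K = 0.330, k = 0.270 s⁻¹)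
    coupling partner + product ⇌ idle adduct, settled at all times (K = 1300 L mol⁻¹)

Monday's 66.1% stands beside the share of 66.1%, and at 200 min that flask holds 67.3%, with coupling partner at 33.3% of its charge. Monday's neighbour, charged with 7.5 × 10⁻⁵ M of coupling partner, has a ceiling of 37.5%, so the share gives 24.8% of intermediate C. That neighbour holds 25.2% at 20.0 min, with 0.185% of its coupling partner left, and intermediate B stands above intermediate C at 38.5%.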